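Write the balance of the second end groups, the limiting reagent of the dawn run, as links plus one unknown loss.

| setting | dusk | autumn | noon | dawn | gamma | epsilon | zeta | theta |
|---|---|---|---|---|---|---|---|---|
| first end groups | 0.050 M | 0.050 M | 0.050 M | 0.050 M | 0.050 M (fed, over 6.0 h) | 0.050 M | 0.050 M | 0.050 M |
| second end groups | 0.050 M | 0.050 M | 0.050 M | 0.025 M | 0.0500 M | 0.0500 M (in portions, 2, over 6.0 h) | 0.0500 M (fed, over 6.0 h) | 0.0500 M |
| protic impurity | 2.5 mM | 1.2 mM | 5 mM | 2.5 mM | 2.50 mM | 2.50 mM | 2.50 mM | 2.50 mM |
| remark | run made earlier | run made earlier | run made earlier | run made earlier | all else is in the flask from the start; the feed brings no volume worth counting | first portion at the start, last at 6.0 h | all else is in the flask from the start; the feed brings no volume worth counting | everything together at the start |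
| time |  |  |  |  | 30 h | 30 h | 30 h | 30 h |

| dusk: time / h | dusk: links / % | autumn: time / h | autumn: links / % | noon: time / h | noon: links / % | dawn: time / h | dawn: links / % |
|---|---|---|---|---|---|---|---|
| 8.00 | 90.8 | 2.50 | 88.6 | 5.00 | 91.9 | 2.50 | 45.8 |
| 15.0 | 92.7 | 6.00 | 91.0 | 10.0 | 93.7 | 6.00 | 44.3 |
| 25.0 | 93.0 | 12.0 | 93.4 | 15.0 | 93.5 | 12.0 | 45.8 |
| 30.0 | 91.4 | 20.0 | 92.6 | 20.0 | 93.9 | 20.0 | 44.4 |

(each reading ± 1 percentage point)



1. the best flask by amount of links, in percent of the first end groups charged; "all alike" if 1.5 percentage points covers them all (gamma / epsilon / zeta / theta / all alike)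
2. amount of links at the end, in percent of the first end groups charged, gamma
3. amount of links at the end, in percent of the first end groups charged, epsilon
4. amount of links at the end, in percent of the first end groups charged, zeta
5. amount of links at the end, in percent of the first end groups charged, theta

With equal charges, late readings level at 93.0% at 1.2 mM, 2.5 mM and 5 mM of protic impurity, so the shortfall reads 3.49 mM. The dawn run loses 9.85% of its second end groups, more than the 7.00% lost with equal charges. A loss sharing the order of link-making would take one fixed share, so I take a loss running at r·c(first end groups), whatever c(second end groups) is while any stands. Links run at k·c(first end groups)·c(second end groups), and the first autumn reading gives k near 62.2 M⁻¹ h⁻¹.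

c(first end groups) cancels from the balance, so a batch loses κ·ln(1 + charge/κ), with κ = r/k. The shortfall gives κ = 0.854 mM. This yields the loss time τ = 1/r = 18.8 h, the mean time a first end group survives the loss alone.

The lost share is the waiting time over τ, the waiting time being the mean time a first end group stands unlinked while second end groups last. Theta's waiting time is 1.31 h, and gamma's balance gives the same loss, so this reckoning holds both near 93.0%. Epsilon is 2 small batches, giving 88.3%. Zeta's waiting time is about half the feed time, and the remainder at the feed's end, where k·c·c equals the feed rate, finishes as a small batch, giving 79.5%.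

The forecast differs, with all alike and 93% for each flask: “So addition order should matter little”.

The flasks give 83.9% for gamma, 89.1% for epsilon, 78.9% for zeta and 92.8% for theta, so theta is best. Gamma falls below this reckoning: its rings are 5.77%, but 9.84% of first end groups remain, with homo dimer at 0.00257 M.

    first end groups + second end groups → links (k = 0.0200 M⁻¹ s⁻¹)
    first end groups + second end groups → rings, rate k2*[first end groups] as long as [second end groups] is above zero (k = 1.40 × 10⁻⁵ s⁻¹)
    first end groups + protic impurity → quenched substrate (k = 1.70 × 10⁻⁴ M⁻¹ s⁻¹)
    2 second end groups → homo dimer (k = 1.40 × 10⁻⁴ M⁻¹ s⁻¹)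

Taking the ring step away turns the gap between theta and zeta from 14 percentage points to −0.17 points. In zeta, mean c(second end groups) over the feed is 0.00352 M, so the selectivity factor k·c(second end groups)·τ is 4.12. This reckoning sends about 19.5% of zeta's turnover to loss, and zeta holds 20.1% rings. The neighbour flask charged with 0.020 M of first end groups ends with 31.2% of its second end groups left. The same τ gives that flask 2.13% rings, and it holds 1.79%.

The readings are simulated from invented constants, noise included.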